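**Retrosynthetic overview**

1. The enal comes last, by allylic oxidation of the C2 isopropenyl methyl; the two tiglates come from diol 17, and the (R)-carbinol at C5 comes from aryl methyl ketone 16 by asymmetric transfer hydrogenation.
2. The strategy rests on the benzene ring (C3a, C4, C5, C6, C7, C7a): apart from the fusion it carries only O1 on C7a and the side-chain carbon on C5, para to each other, with C4, C6 and C7 as CH. This is the substitution pattern that a 2-alkoxydiene and an ynone deliver.
3. Key disconnection: C3a–C4 and C5–C6, i.e. 5-vinyl-2,3-dihydrofuran 11 plus but-3-yn-2-one 12, followed by DDQ dehydrogenation to 14.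
4. Diene 11 comes from anti enynol 10 by gold-catalysed 5-endo-dig closure (O1–C7a bond). C2 and C3 are set by an anti-selective alkoxyallenylzinc addition to methacrolein (relative) and a Sharpless kinetic resolution (absolute).
5. Ring order: dihydrofuran ring first (step 6), benzene ring last (step 7).

Key step: step 7

Reading of the target: (2R,3S), i.e. 2,3-trans on the dihydrofuran ring, and (R) at the side-chain carbinol carbon; atom numbers are those of 2,3-dihydro-1-benzofuran, and vinyl bromide is taken as its commercial THF solution.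

**Route**

Step 1
Reactants: 1 3-(trimethylsilyl)prop-2-yn-1-ol
Product: 2 [3-(methoxymethoxy)prop-1-yn-1-yl]trimethylsilane
Conditions: MOMCl, iPr2NEt, CH2Cl2, 0 °C to rt
Reagents that add atoms: chloromethyl methyl ether (MOMCl), COCCl
Why: Base-mediated O-alkylation of the primary propargylic alcohol by the α-chloro ether (Williamson-type acetal formation) installs the MOM group, which later serves as the chelating α-alkoxy substituent of the allenylzinc and as the C3–O protecting group.

Step 2
Reactants: 2 [3-(methoxymethoxy)prop-1-yn-1-yl]trimethylsilane, 3 methacrolein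
Product: 6 rac-(3R*,4S*)-4-(methoxymethoxy)-2-methyl-6-(trimethylsilyl)hex-1-en-5-yn-3-ol, via lithiated propargyl ether 4 (not isolated), via allenylzinc bromide 5 (not isolated)
Conditions: s-BuLi, THF, −78 °C; ZnBr2, −78 °C; then 3, −78 to −20 °C; aq NH4Cl
Reagents that add atoms: none
Why: This is the known anti-selective propargylation of aldehydes by 3-alkoxyallenylzinc reagents: deprotonation α to oxygen, Li-to-Zn exchange and SE2′ addition through a closed six-membered transition state keep the aldehyde substituent away from the alkoxy group, so the anti 1,2-diol monoether should predominate (relative configuration of the future C2 and C3), with the silyl group directing C–C bond formation to the oxygen-bearing carbon.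

Step 3
Reactants: 6 rac-(3R*,4S*)-4-(methoxymethoxy)-2-methyl-6-(trimethylsilyl)hex-1-en-5-yn-3-ol
Product: 7 (3R,4S)-4-(methoxymethoxy)-2-methyl-6-(trimethylsilyl)hex-1-en-5-yn-3-ol
Conditions: Ti(OiPr)4 (0.2 equiv), D-(−)-diisopropyl tartrate (0.25 equiv), t-BuOOH (0.6 equiv), 4 Å MS, CH2Cl2, −20 °C
Reagents that add atoms: none
Why: Sharpless kinetic resolution of a secondary allylic alcohol: with the D-(−)-tartrate the titanium complex should epoxidise the (3S,4R) enantiomer much faster (its carbinol substituent points away from the delivered oxygen), so the (3R,4S) alcohol is expected to remain enantioenriched once slightly more than half of the material is consumed; the absolute configuration of both stereocentres is selected here.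

Step 4
Reactants: 7 (3R,4S)-4-(methoxymethoxy)-2-methyl-6-(trimethylsilyl)hex-1-en-5-yn-3-ol
Product: 8 (3R,4S)-4-(methoxymethoxy)-2-methylhex-1-en-5-yn-3-ol
Conditions: K2CO3, MeOH, rt
Reagents that add atoms: none
Why: Methoxide-mediated protodesilylation of the alkynylsilane; the MOM acetal, the alkene and both stereocentres are inert to these conditions.

Step 5
Reactants: 8 (3R,4S)-4-(methoxymethoxy)-2-methylhex-1-en-5-yn-3-ol, 9 vinyl bromide
Product: 10 (3R,4S)-4-(methoxymethoxy)-2-methylocta-1,7-dien-5-yn-3-ol
Conditions: Pd(PPh3)4 (3 mol %), CuI (6 mol %), Et2NH, THF, 0 °C to rt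
Reagents that add atoms: none
Why: Sonogashira coupling (oxidative addition of vinyl bromide to zerovalent palladium, transmetalation from the copper acetylide, reductive elimination) builds the 1,3-enyne; the free secondary alcohol and the MOM ether are tolerated in the amine-buffered medium.

Step 6
Reactants: 10 (3R,4S)-4-(methoxymethoxy)-2-methylocta-1,7-dien-5-yn-3-ol
Product: 11 (2R,3S)-5-ethenyl-3-(methoxymethoxy)-2-(prop-1-en-2-yl)-2,3-dihydrofuran
Conditions: AuCl (5 mol %), K2CO3 (20 mol %), MeCN, rt, dark; filtration through basic alumina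
Reagents that add atoms: none
Why: Gold-catalysed cycloisomerisation of a homopropargylic alcohol: π-activation of the alkyne by monovalent gold, anti attack of the hydroxyl on the distal alkyne carbon (5-endo-dig, the 4-exo mode being strained) and protodeauration should give the 2,3-dihydrofuran with its enol ether conjugated to the vinyl group and both stereocentres untouched, while K2CO3 keeps the medium non-acidic so that the allylic C–OMOM bond does not ionise towards the furan.

Step 7
Reactants: 11 (2R,3S)-5-ethenyl-3-(methoxymethoxy)-2-(prop-1-en-2-yl)-2,3-dihydrofuran, 12 but-3-yn-2-one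
Product: 14 1-[(2R,3S)-3-(methoxymethoxy)-2-(prop-1-en-2-yl)-2,3-dihydro-1-benzofuran-5-yl]ethan-1-one, via cyclohexadiene adduct 13 (not isolated)
Conditions: 12 (3 equiv), 2,6-di-tert-butylpyridine (10 mol %), toluene, 70 °C; then DDQ (1.1 equiv), 0 °C to rt
Reagents that add atoms: none
Why: A concerted, asynchronous thermal [4+2] cycloaddition joins the electron-rich cyclic 2-alkoxydiene (ring C=C plus the vinyl group of 11) to the electron-poor ynone, and DDQ then abstracts hydride from the doubly allylic C6 of adduct 13 with loss of the C3a proton to give the arene. The closest known reaction type is the Diels–Alder reaction of 2-alkoxy- and 2-silyloxy-1,3-dienes (vinyl dihydrofurans, 1-vinyl glycals) with acetylenic ketones followed by dehydrogenation of the 1,4-cyclohexadiene to an aryl ether. The benzene ring (C3a–C4–C5–C6–C7–C7a) is closed intermolecularly by the two bonds C3a–C4 and C5–C6 as a six-membered ring annulated on the C3a–C7a edge of the dihydrofuran. No lasting stereocentre is created, since C3a is stereogenic only in 13 and is erased on aromatisation, and C2 and C3 lie outside the reacting atoms and keep their configuration. The step needs regiocontrol (acetyl at C5, not C4), which the O1 donor secures by placing the largest HOMO coefficient on the enol ether β-carbon (future C3a), so that this carbon bonds to the unsubstituted alkyne terminus, a preference reinforced by the lower steric demand of that terminus at the substituted C3a. The hindered pyridine keeps the medium free of acid so that the allylic C3–OMOM bond should not ionise, and DDQ is added only after the diene is consumed.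

Step 8
Reactants: 14 1-[(2R,3S)-3-(methoxymethoxy)-2-(prop-1-en-2-yl)-2,3-dihydro-1-benzofuran-5-yl]ethan-1-one
Product: 16 1-[(2R,3S)-3-hydroxy-2-(prop-1-en-2-yl)-2,3-dihydro-1-benzofuran-5-yl]ethan-1-one, via bromomethyl ether 15 (not isolated)
Conditions: Me2BBr, CH2Cl2, −78 °C; then aq NaHCO3, THF, 0 °C
Reagents that add atoms: none
Why: Guindon-type acetal cleavage: Me2BBr converts the MOM acetal at low temperature into the bromomethyl ether, which aqueous bicarbonate hydrolyses to the alcohol, and because the para acetyl group attenuates donation from O1 at this stage, ionisation of the benzylic C3–O bond (towards the benzofuran or C3 epimerisation) should be slow relative to acetal cleavage.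

Step 9
Reactants: 16 1-[(2R,3S)-3-hydroxy-2-(prop-1-en-2-yl)-2,3-dihydro-1-benzofuran-5-yl]ethan-1-one
Product: 17 (2R,3S)-5-[(1R)-1-hydroxyethyl]-2-(prop-1-en-2-yl)-2,3-dihydro-1-benzofuran-3-ol
Conditions: RuCl[(R,R)-TsDPEN](p-cymene) (1 mol %), HCO2H/Et3N (5:2), CH2Cl2, rt
Reagents that add atoms: none
Why: Noyori asymmetric transfer hydrogenation: the ruthenium hydride/amine pair of the (R,R)-TsDPEN complex delivers hydride and proton to the aryl methyl ketone through a six-membered transition state and should give the (R)-carbinol under catalyst control, while the isolated 1,1-disubstituted alkene and the C3 alcohol are not affected.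

Step 10
Reactants: 17 (2R,3S)-5-[(1R)-1-hydroxyethyl]-2-(prop-1-en-2-yl)-2,3-dihydro-1-benzofuran-3-ol, 18 tiglic acid
Product: 20 (2R,3S)-5-[(1R)-1-{[(2E)-2-methylbut-2-enoyl]oxy}ethyl]-2-(prop-1-en-2-yl)-2,3-dihydro-1-benzofuran-3-yl (2E)-2-methylbut-2-enoate, via tigloyl 2,4,6-trichlorobenzoyl anhydride 19 (not isolated)
Conditions: 18 (3 equiv), 2,4,6-trichlorobenzoyl chloride, Et3N, toluene, rt; then 17, DMAP, rt to 40 °C
Reagents that add atoms: none
Why: Yamaguchi esterification: the mixed anhydride transfers the tigloyl group through the acylpyridinium ion to both secondary hydroxyls with retention at C3 and at the side-chain carbinol (acylation at oxygen), and this activation avoids the vinylketene deconjugation pathway of the acid chloride, so the stable E geometry should be kept.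

Step 11
Reactants: 20 (2R,3S)-5-[(1R)-1-{[(2E)-2-methylbut-2-enoyl]oxy}ethyl]-2-(prop-1-en-2-yl)-2,3-dihydro-1-benzofuran-3-yl (2E)-2-methylbut-2-enoate
Product: 21 (2R,3S)-2-(3-hydroxyprop-1-en-2-yl)-5-[(1R)-1-{[(2E)-2-methylbut-2-enoyl]oxy}ethyl]-2,3-dihydro-1-benzofuran-3-yl (2E)-2-methylbut-2-enoate
Conditions: SeO2 (0.5 equiv), t-BuOOH (3 equiv), CH2Cl2, rt
Reagents that add atoms: tert-butyl hydroperoxide, CC(C)(C)OO (oxygen relayed to carbon through the SeO2 catalyst, O=[Se]=O)
Why: Riley allylic oxidation (Sharpless–Umbreit variant): ene reaction of the Se=O bond with the most electron-rich alkene, the 1,1-disubstituted isopropenyl group, then [2,3]-sigmatropic shift places oxygen on the former methyl carbon, while the electron-poor tiglate alkenes and the C2 methine should react more slowly; any enal formed directly converges in step 12.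

Step 12
Reactants: 21 (2R,3S)-2-(3-hydroxyprop-1-en-2-yl)-5-[(1R)-1-{[(2E)-2-methylbut-2-enoyl]oxy}ethyl]-2,3-dihydro-1-benzofuran-3-yl (2E)-2-methylbut-2-enoate
Product: 22 (2R,3S)-5-[(1R)-1-{[(2E)-2-methylbut-2-enoyl]oxy}ethyl]-2-(3-oxoprop-1-en-2-yl)-2,3-dihydro-1-benzofuran-3-yl (2E)-2-methylbut-2-enoate (CNP0292799.1)
Conditions: MnO2 (activated, excess), CH2Cl2, rt
Reagents that add atoms: none
Why: Chemoselective oxidation of the primary allylic alcohol to the enal on activated manganese dioxide under neutral heterogeneous conditions, which should leave the acid-labile benzylic tiglate, the enoates and all three stereocentres untouched.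

**Compound list**

1 | 3-(trimethylsilyl)prop-2-yn-1-ol | C[Si](C)(C)C#CCO | starting material
2 | [3-(methoxymethoxy)prop-1-yn-1-yl]trimethylsilane | C[Si](C)(C)C#CCOCOC | intermediate
3 | methacrolein | C=C(C)C=O | starting material
4 | [1-(methoxymethoxy)-3-(trimethylsilyl)prop-2-yn-1-yl]lithium (lithiated propargyl ether) | COCOC([Li])C#C[Si](C)(C)C | intermediate
5 | bromo[3-(methoxymethoxy)-1-(trimethylsilyl)propa-1,2-dien-1-yl]zinc (allenylzinc bromide) | COCOC=C=C([Zn]Br)[Si](C)(C)C | intermediate
6 | rac-(3R*,4S*)-4-(methoxymethoxy)-2-methyl-6-(trimethylsilyl)hex-1-en-5-yn-3-ol (racemate; SMILES drawn for the 3R,4S enantiomer) | C=C(C)[C@@H](O)[C@@H](OCOC)C#C[Si](C)(C)C | intermediate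
7 | (3R,4S)-4-(methoxymethoxy)-2-methyl-6-(trimethylsilyl)hex-1-en-5-yn-3-ol | C=C(C)[C@@H](O)[C@@H](OCOC)C#C[Si](C)(C)C | intermediate
8 | (3R,4S)-4-(methoxymethoxy)-2-methylhex-1-en-5-yn-3-ol | C=C(C)[C@@H](O)[C@@H](OCOC)C#C | intermediate
9 | vinyl bromide | C=CBr | starting material
10 | (3R,4S)-4-(methoxymethoxy)-2-methylocta-1,7-dien-5-yn-3-ol | C=C(C)[C@@H](O)[C@@H](OCOC)C#CC=C | intermediate
11 | (2R,3S)-5-ethenyl-3-(methoxymethoxy)-2-(prop-1-en-2-yl)-2,3-dihydrofuran | C=C(C)[C@H]1OC(C=C)=C[C@@H]1OCOC | intermediate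
12 | but-3-yn-2-one | CC(=O)C#C | starting material
13 | 1-[(2R,3S)-3-(methoxymethoxy)-2-(prop-1-en-2-yl)-2,3,3a,6-tetrahydro-1-benzofuran-5-yl]ethan-1-one (C3a unassigned) | C=C(C)[C@H]1OC2=CCC(C(C)=O)=CC2[C@@H]1OCOC | intermediate
14 | 1-[(2R,3S)-3-(methoxymethoxy)-2-(prop-1-en-2-yl)-2,3-dihydro-1-benzofuran-5-yl]ethan-1-one | C=C(C)[C@H]1Oc2ccc(C(C)=O)cc2[C@@H]1OCOC | intermediate
15 | 1-[(2R,3S)-3-(bromomethoxy)-2-(prop-1-en-2-yl)-2,3-dihydro-1-benzofuran-5-yl]ethan-1-one | C=C(C)[C@H]1Oc2ccc(C(C)=O)cc2[C@@H]1OCBr | intermediate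
16 | 1-[(2R,3S)-3-hydroxy-2-(prop-1-en-2-yl)-2,3-dihydro-1-benzofuran-5-yl]ethan-1-one | C=C(C)[C@H]1Oc2ccc(C(C)=O)cc2[C@@H]1O | intermediate
17 | (2R,3S)-5-[(1R)-1-hydroxyethyl]-2-(prop-1-en-2-yl)-2,3-dihydro-1-benzofuran-3-ol | C=C(C)[C@H]1Oc2ccc([C@@H](C)O)cc2[C@@H]1O | intermediate
18 | tiglic acid, (2E)-2-methylbut-2-enoic acid | C/C=C(\C)C(=O)O | starting material
19 | (2E)-2-methylbut-2-enoic 2,4,6-trichlorobenzoic anhydride | C/C=C(\C)C(=O)OC(=O)c1c(Cl)cc(Cl)cc1Cl | intermediate
20 | (2R,3S)-5-[(1R)-1-{[(2E)-2-methylbut-2-enoyl]oxy}ethyl]-2-(prop-1-en-2-yl)-2,3-dihydro-1-benzofuran-3-yl (2E)-2-methylbut-2-enoate | C=C(C)[C@H]1Oc2ccc([C@@H](C)OC(=O)/C(C)=C/C)cc2[C@@H]1OC(=O)/C(C)=C/C | intermediate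
21 | (2R,3S)-2-(3-hydroxyprop-1-en-2-yl)-5-[(1R)-1-{[(2E)-2-methylbut-2-enoyl]oxy}ethyl]-2,3-dihydro-1-benzofuran-3-yl (2E)-2-methylbut-2-enoate | C=C(CO)[C@H]1Oc2ccc([C@@H](C)OC(=O)/C(C)=C/C)cc2[C@@H]1OC(=O)/C(C)=C/C | intermediate
22 | (2R,3S)-5-[(1R)-1-{[(2E)-2-methylbut-2-enoyl]oxy}ethyl]-2-(3-oxoprop-1-en-2-yl)-2,3-dihydro-1-benzofuran-3-yl (2E)-2-methylbut-2-enoate | C=C(C=O)[C@H]1Oc2ccc([C@@H](C)OC(=O)/C(C)=C/C)cc2[C@@H]1OC(=O)/C(C)=C/C | target

**Step count and risks**

Total step count: 12. Longest linear sequence: 12 steps (1 to 22).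

Steps most likely to fail:

Step 7. The cycloaddition at the substituted C3a terminus may be slow enough that thermal or trace-acid loss of the C3 alkoxy group (aromatisation of the diene to a furan) or erosion of regiocontrol competes. The fallback sets out from 11 and uses an alkene dienophile, which reacts at lower temperature with the same para orientation: methyl vinyl ketone at rt in toluene should give the cyclohexene adduct 1-[(2R,3S)-3-(methoxymethoxy)-2-(prop-1-en-2-yl)-2,3,3a,4,5,6-hexahydro-1-benzofuran-5-yl]ethan-1-one F1. A separate twofold dehydrogenation with DDQ (2.2 equiv, dioxane, 60 to 80 °C) then aromatises the ring, and the route is rejoined at 14.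

Step 6. The Lewis-acidic gold centre may ionise the allylic C3–OMOM bond of the product (aromatisation to the furan), or the vinyl enol ether may oligomerise. The fallback sets out from terminal alkyne 8 and closes the ring before the vinyl group is attached. Cycloisomerisation through a molybdenum vinylidene (Mo(CO)6, Et3N, Et2O, hν) in a basic medium should give (2R,3S)-3-(methoxymethoxy)-2-(prop-1-en-2-yl)-2,3-dihydrofuran F2. Lithiation at C5 with t-BuLi (THF, −78 to 0 °C) gives 5-lithio-(2R,3S)-3-(methoxymethoxy)-2-(prop-1-en-2-yl)-2,3-dihydrofuran F3, which is quenched with Bu3SnCl to (2R,3S)-3-(methoxymethoxy)-2-(prop-1-en-2-yl)-5-(tributylstannyl)-2,3-dihydrofuran F4. Stille coupling of F4 with vinyl bromide 9 (Pd(PPh3)4, THF, 50 °C) rejoins the route at 11.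

Step 11. The ene oxidation may be unselective (attack at the tiglate γ-methyl groups or at the C2 methine), and selenous acid may promote solvolysis of the para-alkoxybenzylic tiglate. The fallback sets out from 20 and replaces the selenium ene oxidation by an electrophilic ene chlorination. HOCl generated from Ca(OCl)2 and CO2 (CH2Cl2/H2O, 0 °C) should give the allylic chloride (2R,3S)-2-(3-chloroprop-1-en-2-yl)-5-[(1R)-1-{[(2E)-2-methylbut-2-enoyl]oxy}ethyl]-2,3-dihydro-1-benzofuran-3-yl (2E)-2-methylbut-2-enoate F5. Amine N-oxide oxidation of F5 (N-methylmorpholine N-oxide, MeCN, rt; Kornblum–Ganem type) then leads directly to the enal, rejoining the route at 22.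

**Further compounds**

F1 | step 7 | 1-[(2R,3S)-3-(methoxymethoxy)-2-(prop-1-en-2-yl)-2,3,3a,4,5,6-hexahydro-1-benzofuran-5-yl]ethan-1-one | C=C(C)[C@H]1OC2=CCC(C(C)=O)CC2[C@@H]1OCOC
F2 | step 6 | (2R,3S)-3-(methoxymethoxy)-2-(prop-1-en-2-yl)-2,3-dihydrofuran | C=C(C)[C@H]1OC=C[C@@H]1OCOC
F3 | step 6 | 5-lithio-(2R,3S)-3-(methoxymethoxy)-2-(prop-1-en-2-yl)-2,3-dihydrofuran | C=C(C)[C@H]1OC([Li])=C[C@@H]1OCOC
F4 | step 6 | (2R,3S)-3-(methoxymethoxy)-2-(prop-1-en-2-yl)-5-(tributylstannyl)-2,3-dihydrofuran | C=C(C)[C@H]1OC([Sn](CCCC)(CCCC)CCCC)=C[C@@H]1OCOC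
F5 | step 11 | (2R,3S)-2-(3-chloroprop-1-en-2-yl)-5-[(1R)-1-{[(2E)-2-methylbut-2-enoyl]oxy}ethyl]-2,3-dihydro-1-benzofuran-3-yl (2E)-2-methylbut-2-enoate | C=C(CCl)[C@H]1Oc2ccc([C@@H](C)OC(=O)/C(C)=C/C)cc2[C@@H]1OC(=O)/C(C)=C/C
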